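**Plan**

1. Numbering: core C1–C9 (C1 prenyl, C3 aroyl, C5 side chain C1'–C6', C7 prenyl C1''–C3'', C8 CMe2, C9 bridging carbonyl). Feature: the endo prenyl group on C7 lies over the C2–C3–C4 triketone bridge, so its first carbon C1'' can be bonded for a time to C3; this C3–C1'' bond joins ring C1/C8/C7/C6/C5/C9 and ring C3/C4/C5/C6/C7/C1'' into an adamantane that stores the C7 configuration.
2. Retrosynthesis: cut C2''=C3'' (cross-metathesis), C1''–C2'' (vinyl addition after retro-aldol cleavage of C3–C1''), then C5–C6, C1–C8 and C3–C1'' together (acylphloroglucinol 25 plus enal acetate 31), then the three aryl–carbon bonds of 25 and the C4' oxygen.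
3. Forward: (S)-lavandulyl iodide (Evans alkylation) is joined to MOM-protected bromophloroglucinol by Negishi coupling; Shi epoxidation and epoxide-to-allylic-alcohol isomerisation finish the side chain; prenyl and aroyl enter by ortho-lithiation; acid frees 25.
4. The annulation closes the cyclohexanone ring, then the cage ring; retro-aldol/vinylcerium addition, Tsuji deoxygenation, metathesis and desilylation give the target.
5. Stereochemistry: C2' from the Evans alkylation, C4' from the Shi epoxidation, C1 and C5 from the chiral ammonium ion pair, C7 from the aldol trap (kept through the retro-aldol step); C3 of the cage and the carbinol centres on C1'' are temporary.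

Key step: step 18

Assumption: the target is treated as the enol tautomer of its SMILES (C4–OH, C2=O), and the cinchonidine-derived dimeric ammonium salt is taken to give the (1R,5R) core; its cinchonine-derived pseudo-enantiomer is used instead if a trial on the symmetrical bis-prenyl analogue shows the opposite sense.

**Route**

Step 1
Reactants: 1 (S)-4-benzyl-1,3-oxazolidin-2-one; 2 3-methylbut-2-enoyl chloride
Product: 4 (S)-4-benzyl-3-(3-methylbut-2-enoyl)-1,3-oxazolidin-2-one, via lithium oxazolidinide 3 (not isolated)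
Conditions: n-BuLi, THF, −78 °C; then 2, −78 → 0 °C
Reagents that add atoms: none
Why: N-acylation of a lithiated oxazolidinone with an acid chloride (Evans imide formation) is routine and the conjugated acid chloride is not enolised at −78 °C.

Step 2
Reactants: 4 (S)-4-benzyl-3-(3-methylbut-2-enoyl)-1,3-oxazolidin-2-one; 5 prenyl bromide
Product: 7 (4S)-4-benzyl-3-[(2S)-5-methyl-2-(prop-1-en-2-yl)hex-4-enoyl]-1,3-oxazolidin-2-one, via sodium dienolate 6 (not isolated)
Conditions: NaN(SiMe3)2, THF, −78 °C; then 5, −78 → −40 °C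
Reagents that add atoms: none
Why: Deconjugative Evans alkylation, in which γ-deprotonation gives the chelated Z-dienolate 6 and prenyl bromide enters at the α-carbon on the face away from the benzyl group, which sets the (2S) centre and leaves the double bond as the isopropenyl group.

Step 3
Reactants: 7 (4S)-4-benzyl-3-[(2S)-5-methyl-2-(prop-1-en-2-yl)hex-4-enoyl]-1,3-oxazolidin-2-one
Product: 8 (S)-lavandulol
Conditions: LiBH4, MeOH (1 equiv), Et2O, 0 °C
Reagents that add atoms: none
Why: Reductive cleavage of the N-acyl oxazolidinone by borohydride attacks the exocyclic carbonyl and should free the primary alcohol without touching the β,γ-alkene or the α-stereocentre.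

Step 4
Reactants: 8 (S)-lavandulol
Product: 9 (S)-lavandulyl iodide
Conditions: I2, PPh3, imidazole, CH2Cl2, 0 °C → rt
Reagents that add atoms: iodine, II
Why: Appel-type iodination replaces the primary hydroxyl by SN2 at the CH2 group, so the neighbouring stereocentre is not involved.

Step 5
Reactants: 10 phloroglucinol
Product: 11 1,3,5-tris(methoxymethoxy)benzene
Conditions: MOMCl, i-Pr2NEt, DMF, 0 °C → rt
Reagents that add atoms: chloromethyl methyl ether, COCCl
Why: Williamson-type O-alkylation with the hard electrophile MOMCl gives the tris-acetal, which is base-stable and directs ortho-lithiation.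

Step 6
Reactants: 11 1,3,5-tris(methoxymethoxy)benzene
Product: 12 2-bromo-1,3,5-tris(methoxymethoxy)benzene
Conditions: NBS (1.0 equiv), CH2Cl2, −40 → 0 °C
Reagents that add atoms: N-bromosuccinimide, O=C1CCC(=O)N1Br
Why: Electrophilic aromatic bromination of the strongly activated arene should stop at the monobromide because the three free positions are equivalent and the first bromine deactivates the ring slightly.

Step 7
Reactants: 9 (S)-lavandulyl iodide; 12 2-bromo-1,3,5-tris(methoxymethoxy)benzene
Product: 14 2-[(2R)-5-methyl-2-(prop-1-en-2-yl)hex-4-en-1-yl]-1,3,5-tris(methoxymethoxy)benzene, via lavandulylzinc iodide 13 (not isolated)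
Conditions: Zn dust (activated with BrCH2CH2Br and Me3SiCl), LiCl, THF, 40 °C; then 12, Pd(OAc)2 (2 mol%), SPhos (4 mol%), THF, 60 °C
Reagents that add atoms: none
Why: Negishi sp3–sp2 cross-coupling, in which zinc inserts into the primary C–I bond and the bulky biarylphosphine lets the hindered, electron-rich aryl bromide couple faster than β-hydride elimination; the stereocentre is β to zinc and keeps its arrangement (the descriptor changes by priority only).

Step 8
Reactants: 14 2-[(2R)-5-methyl-2-(prop-1-en-2-yl)hex-4-en-1-yl]-1,3,5-tris(methoxymethoxy)benzene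
Product: 15 2-{(2S)-2-{[(2R)-3,3-dimethyloxiran-2-yl]methyl}-3-methylbut-3-en-1-yl}-1,3,5-tris(methoxymethoxy)benzene
Conditions: D-fructose-derived Shi ketone (30 mol%), KHSO5 (as 2KHSO5·KHSO4·K2SO4), K2CO3, Bu4NHSO4, MeCN–CH2(OMe)2–aq. Na2B4O7 buffer, 0 °C
Reagents that add atoms: potassium peroxymonosulfate, [K+].[O-]S(=O)(=O)OO
Why: Shi asymmetric epoxidation, in which the chiral dioxirane reacts with the trisubstituted alkene much faster than with the 1,1-disubstituted isopropenyl group and, under reagent control, delivers oxygen to the face that gives the (R)-oxirane carbon (later C4').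

Step 9
Reactants: 15 2-{(2S)-2-{[(2R)-3,3-dimethyloxiran-2-yl]methyl}-3-methylbut-3-en-1-yl}-1,3,5-tris(methoxymethoxy)benzene
Product: 16 2-[(2S,4R)-4-hydroxy-5-methyl-2-(prop-1-en-2-yl)hex-5-en-1-yl]-1,3,5-tris(methoxymethoxy)benzene
Conditions: 2,2,6,6-tetramethylpiperidine, n-BuLi, then Et2AlCl, toluene, 0 °C; then 15, 0 °C → rt; aq. potassium sodium tartrate
Reagents that add atoms: none
Why: Aluminium-amide-promoted isomerisation of a trisubstituted epoxide to an allylic alcohol, in which aluminium binds the oxirane oxygen and the hindered amide removes a methyl proton, so the C–O bond at the stereocentre is never broken and the (R) configuration is kept.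

Step 10
Reactants: 16 2-[(2S,4R)-4-hydroxy-5-methyl-2-(prop-1-en-2-yl)hex-5-en-1-yl]-1,3,5-tris(methoxymethoxy)benzene
Product: 17 2-[(2S,4R)-4-(tert-butyldiphenylsilyloxy)-5-methyl-2-(prop-1-en-2-yl)hex-5-en-1-yl]-1,3,5-tris(methoxymethoxy)benzene
Conditions: TBDPSCl, imidazole, DMAP (cat.), DMF, rt → 40 °C
Reagents that add atoms: tert-butyl(chloro)diphenylsilane, CC(C)(C)[Si](Cl)(c1ccccc1)c1ccccc1
Why: Silylation of the secondary allylic alcohol gives an ether that should survive organolithiums, the later acid acetal cleavage, cold hydroxide and organocerium reagents.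

Step 11
Reactants: 17 2-[(2S,4R)-4-(tert-butyldiphenylsilyloxy)-5-methyl-2-(prop-1-en-2-yl)hex-5-en-1-yl]-1,3,5-tris(methoxymethoxy)benzene; 5 prenyl bromide
Product: 19 2-[(2S,4R)-4-(tert-butyldiphenylsilyloxy)-5-methyl-2-(prop-1-en-2-yl)hex-5-en-1-yl]-4-(3-methylbut-2-en-1-yl)-1,3,5-tris(methoxymethoxy)benzene, via aryllithium 18 (not isolated)
Conditions: n-BuLi, THF, 0 °C; then CuI (10 mol%), 5, −78 → 0 °C
Reagents that add atoms: none
Why: Directed ortho-metalation between two MOM-oxy groups followed by copper-catalysed SN2 allylation; the two free ring positions are equivalent, so one constitution results.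

Step 12
Reactants: 20 3,4-dihydroxybenzaldehyde
Product: 21 3,4-bis(triisopropylsilyloxy)benzaldehyde
Conditions: TIPSCl, imidazole, DMF, rt
Reagents that add atoms: chlorotri(propan-2-yl)silane, CC(C)[Si](Cl)(C(C)C)C(C)C
Why: Standard silylation of the catechol; the triisopropylsilyl aryl ethers tolerate organolithium addition, acid and cold hydroxide and leave together with the alkyl silyl ether in the last step.

Step 13
Reactants: 19 prenylated tris-MOM arene; 21 3,4-bis(triisopropylsilyloxy)benzaldehyde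
Product: 23 diarylmethanol (2,4,6-tris-MOM-oxy ring carrying prenyl and the silylated side chain; both carbinol epimers), via aryllithium 22 (not isolated)
Conditions: n-BuLi, THF, 0 °C; then 21, −78 → 0 °C; H2O
Reagents that add atoms: none
Why: Directed ortho-metalation of the last ring C–H and 1,2-addition of the aryllithium to the aldehyde; the new carbinol centre is formed without control and is removed by the oxidation that follows.

Step 14
Reactants: 23 diarylmethanol
Product: 24 benzophenone (tris-MOM ether of 25)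
Conditions: Dess–Martin periodinane, pyridine, CH2Cl2, 0 °C → rt
Reagents that add atoms: none
Why: Dess–Martin oxidation of the doubly benzylic alcohol under buffered conditions should leave alkenes, acetals and silyl ethers untouched.

Step 15
Reactants: 24 benzophenone (tris-MOM ether of 25)
Product: 25 {3,4-bis(triisopropylsilyloxy)phenyl}{3-[(2S,4R)-4-(tert-butyldiphenylsilyloxy)-5-methyl-2-(prop-1-en-2-yl)hex-5-en-1-yl]-2,4,6-trihydroxy-5-(3-methylbut-2-en-1-yl)phenyl}methanone
Conditions: HCl (3 M aq.)/MeOH, 40 °C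
Reagents that add atoms: none
Why: Acid-catalysed acetal exchange (methanolysis of aryl MOM ethers) frees the phloroglucinol, the aryl TIPS and alkyl TBDPS ethers being far more acid-stable than the acetals.

Step 16
Reactants: 26 2-bromo-3,3-diethoxyprop-1-ene; 27 acetone
Product: 30 3-(diethoxymethyl)-2-methylbut-3-en-2-yl acetate, via vinyllithium acetal 28 (not isolated), via lithium tertiary alkoxide 29 (not isolated)
Conditions: n-BuLi, THF, −78 °C; 27, −78 °C; Ac2O, −78 °C → rt
Reagents that add atoms: acetic anhydride, CC(=O)OC(C)=O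
Why: Bromine–lithium exchange gives the α-lithioacrolein acetal, which adds to acetone (1,2-addition), and the hindered lithium alkoxide is acetylated in the same flask.

Step 17
Reactants: 30 3-(diethoxymethyl)-2-methylbut-3-en-2-yl acetate
Product: 31 3-formyl-2-methylbut-3-en-2-yl acetate
Conditions: HCl (1 M aq.), THF, 0 °C
Reagents that add atoms: water, O
Why: Mild acid hydrolysis of the diethyl acetal unmasks the enal, and the tertiary acetate is stable to cold dilute acid.

Step 18
Reactants: 25 acylphloroglucinol (aroyl at C3, prenyl at C1, silylated side chain at C5); 31 3-formyl-2-methylbut-3-en-2-yl acetate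
Product: 34 adamantane alcohol (tetraketone cage in which C1'' links C3 to C7 and carries OH; both C1'' epimers), via C5-alkylated dienone 32 (not isolated), via bicyclic C7 aldehyde 33 (not isolated)
Conditions: 25, 31 (2 equiv), N,N'-(naphthalene-2,7-diyldimethylene)bis(O-allylhydrocinchonidinium) dibromide (25 mol%), 4 Å molecular sieves, CH2Cl2, −50 °C; CsOH·H2O (5 equiv) added last
Reagents that add atoms: none
Why: The closest known reaction type is the enantioselective alkylative dearomatisation–annulation of 2-acyl-4,6-dialkylphloroglucinols with α-(1-acyloxyalkyl) enals under a chiral ammonium phenolate ion pair, and 25 belongs to that class: the phenolate adds through C5 to the methylene carbon of 31 (Michael addition), acetate leaves by E1cB to give 32, C1 adds to the new β,β-dimethyl enal to give 33, and the C3 enolate adds to the formyl group. The cyclohexanone ring (C1, C8, C7, C6, C5, C9) closes by a 6-endo-trig Michael addition and the cage ring (C3, C4, C5, C6, C7, C1'') by a 6-(enolendo)-exo-trig aldol addition. C5 is set by the face that the chiral cation leaves open and C1 follows because the three-carbon bridge can span only that face; C7 epimerises through the aldehyde enolate and only its endo epimer reaches C3, so the aldol drains the mixture into one configuration; C3 is fixed by the cage, and C1'' forms as both epimers, which is harmless because step 19 erases it. The step needs C- rather than O-alkylation, which the soft chelated acylphloroglucinolate and the reversibility of oxa-Michael adducts should provide, and it needs C5 rather than C1 to make the first bond. The ion pair does not settle that order, since attack by C1 from the opposite face is its equal partner; the order rests on the substrate alone, where C5 carries a saturated and so more electron-releasing CH2 group than the allylic CH2 on C1, and the bulky silyl ether sits four atoms from C5.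

Step 19
Reactants: 34 adamantane alcohol
Product: 36 bicyclic triketone enol with endo 1-hydroxyprop-2-en-1-yl group on C7 (both carbinol epimers), via lithium enolate aldehyde 35 (not isolated)
Conditions: LiN(i-Pr)2, THF, −78 → −40 °C; then CH2=CHMgBr/CeCl3 (premixed in THF), −78 °C; aq. NH4Cl
Reagents that add atoms: vinylmagnesium bromide, C=C[Mg]Br
Why: Retro-aldol fragmentation of the lithium aldolate to the stabilised triketone enolate 35, then 1,2-addition of the weakly basic vinylcerium reagent to the freed aldehyde faster than it can enolise, so C7 stays endo; the new carbinol centre is uncontrolled and is removed in step 21, and a vinyl rather than a 2-methylpropenyl nucleophile is used so that the later hydride delivery gives the right alkene.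

Step 20
Reactants: 36 C7 allylic alcohol
Product: 38 C7 1-(methoxycarbonyloxy)prop-2-en-1-yl compound with free triketone enol, via enol bis-carbonate 37 (not isolated)
Conditions: ClCO2Me, pyridine, DMAP (cat.), CH2Cl2, 0 °C; then MeOH, aq. NaHCO3, 0 °C
Reagents that add atoms: methyl chloroformate, COC(=O)Cl
Why: O-acylation with a chloroformate; the enol carbonate formed alongside is a vinylogous mixed anhydride and should be cleaved selectively by bicarbonate/methanol, leaving the allylic carbonate.

Step 21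
Reactants: 38 allylic methyl carbonate
Product: 39 C7-allyl bicyclic triketone enol (silyl ethers intact)
Conditions: Pd2(dba)3·CHCl3 (5 mol%), n-Bu3P (20 mol%), HCO2H, Et3N, THF, 40 °C
Reagents that add atoms: none
Why: Tsuji reduction of an allylic carbonate with formate, in which zerovalent palladium ionises the carbonate and the allylpalladium formate loses CO2 and delivers hydride to the more substituted terminus C1'', giving C7–CH2–CH=CH2 with no new stereocentre; an O-allyl enol ether formed by capture of the allyl complex would be re-ionised and drain to the same product.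

Step 22
Reactants: 39 C7-allyl bicyclic triketone enol
Product: 40 tris-silyl ether of the target (C7 prenyl)
Conditions: second-generation Grubbs catalyst RuCl2(=CHPh)(H2IMes)(PCy3) (10 mol%), 2-methylbut-2-ene/CH2Cl2, 40 °C
Reagents that add atoms: 2-methylbut-2-ene, CC=C(C)C
Why: Olefin cross-metathesis of the monosubstituted alkene with excess 2-methylbut-2-ene converts allyl into prenyl, while the 1,1-disubstituted isopropenyl groups and the trisubstituted C1 prenyl group are poor metathesis partners under these conditions.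

Step 23
Reactants: 40 tris-silyl ether of the target
Product: 41 (1R,5R,7R)-3-(3,4-dihydroxybenzoyl)-4-hydroxy-5-[(2S,4R)-4-hydroxy-5-methyl-2-(prop-1-en-2-yl)hex-5-en-1-yl]-8,8-dimethyl-1,7-bis(3-methylbut-2-en-1-yl)bicyclo[3.3.1]non-3-ene-2,9-dione
Conditions: Bu4NF, AcOH (1:1), THF, 0 °C → rt, argon
Reagents that add atoms: none
Why: Fluoride-mediated desilylation buffered with acetic acid should remove the two aryl TIPS ethers and the secondary TBDPS ether without acid- or base-induced cyclisation of the prenyl groups onto the enol.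

**Compound list**

1 | (S)-4-benzyl-1,3-oxazolidin-2-one | O=C1N[C@@H](Cc2ccccc2)CO1 | starting material
2 | 3-methylbut-2-enoyl chloride | CC(C)=CC(Cl)=O | starting material
3 | N-lithio derivative of 1 | [Li]N1[C@@H](Cc2ccccc2)COC1=O | intermediate
4 | (S)-4-benzyl-3-(3-methylbut-2-enoyl)-1,3-oxazolidin-2-one | CC(C)=CC(=O)N1[C@@H](Cc2ccccc2)COC1=O | intermediate
5 | prenyl bromide (1-bromo-3-methylbut-2-ene) | CC(C)=CCBr | starting material
6 | sodium (Z)-dienolate of 4 | [Na+].[O-]/C(=C\C(C)=C)N1[C@@H](Cc2ccccc2)COC1=O | intermediate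
7 | (4S)-4-benzyl-3-[(2S)-5-methyl-2-(prop-1-en-2-yl)hex-4-enoyl]-1,3-oxazolidin-2-one | C=C(C)[C@H](CC=C(C)C)C(=O)N1[C@@H](Cc2ccccc2)COC1=O | intermediate
8 | (S)-lavandulol, (2S)-5-methyl-2-(prop-1-en-2-yl)hex-4-en-1-ol | C=C(C)[C@H](CC=C(C)C)CO | intermediate
9 | (S)-lavandulyl iodide, (2S)-1-iodo-5-methyl-2-(prop-1-en-2-yl)hex-4-ene | C=C(C)[C@H](CC=C(C)C)CI | intermediate
10 | phloroglucinol | Oc1cc(O)cc(O)c1 | starting material
11 | 1,3,5-tris(methoxymethoxy)benzene | COCOc1cc(OCOC)cc(OCOC)c1 | intermediate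
12 | 2-bromo-1,3,5-tris(methoxymethoxy)benzene | COCOc1cc(OCOC)c(Br)c(OCOC)c1 | intermediate
13 | (S)-lavandulylzinc iodide | C=C(C)[C@H](CC=C(C)C)C[Zn]I | intermediate
14 | 2-[(2R)-5-methyl-2-(prop-1-en-2-yl)hex-4-en-1-yl]-1,3,5-tris(methoxymethoxy)benzene (same spatial arrangement as in 8) | C=C(C)[C@H](CC=C(C)C)Cc1c(OCOC)cc(OCOC)cc1OCOC | intermediate
15 | 2-{(2S)-2-{[(2R)-3,3-dimethyloxiran-2-yl]methyl}-3-methylbut-3-en-1-yl}-1,3,5-tris(methoxymethoxy)benzene | C=C(C)[C@H](C[C@H]1OC1(C)C)Cc1c(OCOC)cc(OCOC)cc1OCOC | intermediate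
16 | 2-[(2S,4R)-4-hydroxy-5-methyl-2-(prop-1-en-2-yl)hex-5-en-1-yl]-1,3,5-tris(methoxymethoxy)benzene | C=C(C)[C@H](C[C@@H](O)C(=C)C)Cc1c(OCOC)cc(OCOC)cc1OCOC | intermediate
17 | 2-[(2S,4R)-4-(tert-butyldiphenylsilyloxy)-5-methyl-2-(prop-1-en-2-yl)hex-5-en-1-yl]-1,3,5-tris(methoxymethoxy)benzene | C=C(C)[C@H](C[C@@H](O[Si](c1ccccc1)(c1ccccc1)C(C)(C)C)C(=C)C)Cc1c(OCOC)cc(OCOC)cc1OCOC | intermediate
18 | aryllithium from 17 (lithium at a ring CH between two MOM-oxy groups) | C=C(C)[C@H](C[C@@H](O[Si](c1ccccc1)(c1ccccc1)C(C)(C)C)C(=C)C)Cc1c(OCOC)cc(OCOC)c([Li])c1OCOC | intermediate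
19 | 2-[(2S,4R)-4-(tert-butyldiphenylsilyloxy)-5-methyl-2-(prop-1-en-2-yl)hex-5-en-1-yl]-4-(3-methylbut-2-en-1-yl)-1,3,5-tris(methoxymethoxy)benzene | C=C(C)[C@H](C[C@@H](O[Si](c1ccccc1)(c1ccccc1)C(C)(C)C)C(=C)C)Cc1c(OCOC)cc(OCOC)c(CC=C(C)C)c1OCOC | intermediate
20 | 3,4-dihydroxybenzaldehyde | O=Cc1ccc(O)c(O)c1 | starting material
21 | 3,4-bis(triisopropylsilyloxy)benzaldehyde | O=Cc1ccc(O[Si](C(C)C)(C(C)C)C(C)C)c(O[Si](C(C)C)(C(C)C)C(C)C)c1 | intermediate
22 | aryllithium from 19 (lithium at the last ring CH) | C=C(C)[C@H](C[C@@H](O[Si](c1ccccc1)(c1ccccc1)C(C)(C)C)C(=C)C)Cc1c(OCOC)c([Li])c(OCOC)c(CC=C(C)C)c1OCOC | intermediate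
23 | {3,4-bis(triisopropylsilyloxy)phenyl}{3-[(2S,4R)-4-(tert-butyldiphenylsilyloxy)-5-methyl-2-(prop-1-en-2-yl)hex-5-en-1-yl]-2,4,6-tris(methoxymethoxy)-5-(3-methylbut-2-en-1-yl)phenyl}methanol, both carbinol epimers | C=C(C)[C@H](C[C@@H](O[Si](c1ccccc1)(c1ccccc1)C(C)(C)C)C(=C)C)Cc1c(OCOC)c(C(O)c2ccc(O[Si](C(C)C)(C(C)C)C(C)C)c(O[Si](C(C)C)(C(C)C)C(C)C)c2)c(OCOC)c(CC=C(C)C)c1OCOC | intermediate
24 | methanone corresponding to 23 (tris-MOM ether of 25) | C=C(C)[C@H](C[C@@H](O[Si](c1ccccc1)(c1ccccc1)C(C)(C)C)C(=C)C)Cc1c(OCOC)c(C(=O)c2ccc(O[Si](C(C)C)(C(C)C)C(C)C)c(O[Si](C(C)C)(C(C)C)C(C)C)c2)c(OCOC)c(CC=C(C)C)c1OCOC | intermediate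
25 | {3,4-bis(triisopropylsilyloxy)phenyl}{3-[(2S,4R)-4-(tert-butyldiphenylsilyloxy)-5-methyl-2-(prop-1-en-2-yl)hex-5-en-1-yl]-2,4,6-trihydroxy-5-(3-methylbut-2-en-1-yl)phenyl}methanone | C=C(C)[C@H](C[C@@H](O[Si](c1ccccc1)(c1ccccc1)C(C)(C)C)C(=C)C)Cc1c(O)c(C(=O)c2ccc(O[Si](C(C)C)(C(C)C)C(C)C)c(O[Si](C(C)C)(C(C)C)C(C)C)c2)c(O)c(CC=C(C)C)c1O | intermediate
26 | 2-bromo-3,3-diethoxyprop-1-ene | C=C(Br)C(OCC)OCC | starting material
27 | acetone | CC(C)=O | starting material
28 | 2-lithio-3,3-diethoxyprop-1-ene | C=C([Li])C(OCC)OCC | intermediate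
29 | lithium 3-(diethoxymethyl)-2-methylbut-3-en-2-olate | C=C(C(OCC)OCC)C(C)(C)O[Li] | intermediate
30 | 3-(diethoxymethyl)-2-methylbut-3-en-2-yl acetate | C=C(C(OCC)OCC)C(C)(C)OC(C)=O | intermediate
31 | 3-formyl-2-methylbut-3-en-2-yl acetate | C=C(C=O)C(C)(C)OC(C)=O | intermediate
32 | dienone from 25, dearomatised at C5, which carries the side chain and a 2-formyl-3-methylbut-2-en-1-yl group (C5 configured as in 41) | C=C(C)[C@H](C[C@@H](O[Si](c1ccccc1)(c1ccccc1)C(C)(C)C)C(=C)C)C[C@@]1(CC(C=O)=C(C)C)C(=O)C(C(=O)c2ccc(O[Si](C(C)C)(C(C)C)C(C)C)c(O[Si](C(C)C)(C(C)C)C(C)C)c2)=C(O)C(CC=C(C)C)=C1O | intermediate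
33 | 7-formyl bicyclo[3.3.1]nonane triketone enol (C1 and C5 as in 41, C7 epimers in equilibrium) | C=C(C)[C@H](C[C@@H](O[Si](c1ccccc1)(c1ccccc1)C(C)(C)C)C(=C)C)C[C@@]12CC(C=O)C(C)(C)[C@@](CC=C(C)C)(C(=O)C(C(=O)c3ccc(O[Si](C(C)C)(C(C)C)C(C)C)c(O[Si](C(C)C)(C(C)C)C(C)C)c3)=C1O)C2=O | intermediate
34 | adamantane alcohol: 2,4,9-trioxo cage with aroyl on C3, prenyl on C1, side chain on C5, gem-dimethyl C8 and CH(OH) bridge C1'' between C3 and C7 (C1, C5, C7 as in 41; both C1'' epimers) | C=C(C)[C@H](C[C@@H](O[Si](c1ccccc1)(c1ccccc1)C(C)(C)C)C(=C)C)C[C@@]12C[C@@H]3C(C)(C)[C@@](CC=C(C)C)(C(=O)[C@](C(=O)c4ccc(O[Si](C(C)C)(C(C)C)C(C)C)c(O[Si](C(C)C)(C(C)C)C(C)C)c4)(C1=O)C3O)C2=O | intermediate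
35 | lithium triketone enolate with endo formyl group on C7 (retro-aldol product of 34) | [Li+].C=C(C)[C@H](C[C@@H](O[Si](c1ccccc1)(c1ccccc1)C(C)(C)C)C(=C)C)C[C@@]12C[C@@H](C=O)C(C)(C)[C@@](CC=C(C)C)(C(=O)C(C(=O)c3ccc(O[Si](C(C)C)(C(C)C)C(C)C)c(O[Si](C(C)C)(C(C)C)C(C)C)c3)=C1[O-])C2=O | intermediate
36 | 3-[3,4-bis(triisopropylsilyloxy)benzoyl]-5-[(2S,4R)-4-(tert-butyldiphenylsilyloxy)-5-methyl-2-(prop-1-en-2-yl)hex-5-en-1-yl]-4-hydroxy-7-(1-hydroxyprop-2-en-1-yl)-8,8-dimethyl-1-(3-methylbut-2-en-1-yl)bicyclo[3.3.1]non-3-ene-2,9-dione, core as in 41, both carbinol epimers | C=C(C)[C@H](C[C@@H](O[Si](c1ccccc1)(c1ccccc1)C(C)(C)C)C(=C)C)C[C@@]12C[C@@H](C(O)C=C)C(C)(C)[C@@](CC=C(C)C)(C(=O)C(C(=O)c3ccc(O[Si](C(C)C)(C(C)C)C(C)C)c(O[Si](C(C)C)(C(C)C)C(C)C)c3)=C1O)C2=O | intermediate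
37 | bis(methyl carbonate) of 36 (allylic carbonate and enol carbonate) | C=C(C)[C@H](C[C@@H](O[Si](c1ccccc1)(c1ccccc1)C(C)(C)C)C(=C)C)C[C@@]12C[C@@H](C(OC(=O)OC)C=C)C(C)(C)[C@@](CC=C(C)C)(C(=O)C(C(=O)c3ccc(O[Si](C(C)C)(C(C)C)C(C)C)c(O[Si](C(C)C)(C(C)C)C(C)C)c3)=C1OC(=O)OC)C2=O | intermediate
38 | allylic methyl carbonate of 36 with free enol | C=C(C)[C@H](C[C@@H](O[Si](c1ccccc1)(c1ccccc1)C(C)(C)C)C(=C)C)C[C@@]12C[C@@H](C(OC(=O)OC)C=C)C(C)(C)[C@@](CC=C(C)C)(C(=O)C(C(=O)c3ccc(O[Si](C(C)C)(C(C)C)C(C)C)c(O[Si](C(C)C)(C(C)C)C(C)C)c3)=C1O)C2=O | intermediate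
39 | 7-(prop-2-en-1-yl) analogue of 40 (endo allyl on C7) | C=C(C)[C@H](C[C@@H](O[Si](c1ccccc1)(c1ccccc1)C(C)(C)C)C(=C)C)C[C@@]12C[C@@H](CC=C)C(C)(C)[C@@](CC=C(C)C)(C(=O)C(C(=O)c3ccc(O[Si](C(C)C)(C(C)C)C(C)C)c(O[Si](C(C)C)(C(C)C)C(C)C)c3)=C1O)C2=O | intermediate
40 | tris-silyl ether of 41 (catechol as bis-TIPS ether, C4'-OTBDPS) | C=C(C)[C@H](C[C@@H](O[Si](c1ccccc1)(c1ccccc1)C(C)(C)C)C(=C)C)C[C@@]12C[C@@H](CC=C(C)C)C(C)(C)[C@@](CC=C(C)C)(C(=O)C(C(=O)c3ccc(O[Si](C(C)C)(C(C)C)C(C)C)c(O[Si](C(C)C)(C(C)C)C(C)C)c3)=C1O)C2=O | intermediate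
41 | (1R,5R,7R)-3-(3,4-dihydroxybenzoyl)-4-hydroxy-5-[(2S,4R)-4-hydroxy-5-methyl-2-(prop-1-en-2-yl)hex-5-en-1-yl]-8,8-dimethyl-1,7-bis(3-methylbut-2-en-1-yl)bicyclo[3.3.1]non-3-ene-2,9-dione | C=C(C)[C@H](C[C@@H](O)C(=C)C)C[C@@]12C[C@@H](CC=C(C)C)C(C)(C)[C@@](CC=C(C)C)(C(=O)C(C(=O)c3ccc(O)c(O)c3)=C1O)C2=O | target

**Step count and risks**

Total steps: 23. Longest linear sequence: 18 steps (steps 1–4, 7–11, 13–15, 18–23).

Steps most likely to fail:

Step 18. The first Michael addition may start at C1 instead of C5, which would place the gem-dimethyl carbon next to the side-chain bridgehead; the ion pair fixes the absolute sense but not this order, and the β-branch of the side chain works against the electronic preference for C5. Fallback: make the first C–C bond reversible so that the ring-closing Michael addition decides, since that step is much more sensitive to the group on the attacking carbon. Starting from 26 and 27, the alkoxide 29 is trapped with methyl chloroformate to give 3-(diethoxymethyl)-2-methylbut-3-en-2-yl methyl carbonate F1, and acetal hydrolysis gives 3-formyl-2-methylbut-3-en-2-yl methyl carbonate F2. Treating 25 with F2 and Pd(PPh3)4 in THF, then K2CO3 (Tsuji–Trost allylation), should let the O- and C-allylated phloroglucinols interconvert through the allylpalladium complex. Only the C5-allylated isomer offers the less hindered prenyl-bearing C1 to the CMe2 terminus, so it should close and be trapped by the aldol, and the route is rejoined at 34. The chiral ammonium salt can be kept as co-catalyst; without it the two cores are diastereomers because of the side chain and would be separated at 34.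

Step 21. The allylpalladium intermediate may be captured by the neighbouring triketone enolate oxygen, lose a β-hydrogen to a diene, or take hydride at the wrong terminus. Fallback: leave allyl-metal chemistry and build the prenyl group by two Wittig reactions. Starting from 34, the enolate aldehyde 35 is generated as in step 19 and treated with methoxymethylenetriphenylphosphorane to give the C7 2-methoxyvinyl compound F3. Mild aqueous acid gives the C7 2-oxoethyl compound F4, in which any homo-aldol closure onto C3 is reversible under base. Isopropylidenetriphenylphosphorane then gives 40 directly, which also bypasses steps 20 and 22.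

Step 15. As the acetals fall, acid may close the prenyl group onto the neighbouring free phenol (chroman formation). Fallback: cleave the acetals before the prenyl group is present and introduce it last by classical C-alkylation. Starting from 17, ortho-lithiation and addition to 21 gives the prenyl-free diarylmethanol F5, and Dess–Martin oxidation gives the benzophenone F6. Acid methanolysis then gives the 2-aroyl-4-alkylphloroglucinol F7. C-prenylation of F7 with 5 at its only free ring carbon (aqueous KOH or DBU) rejoins the route at 25.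

Further compounds
F1 | step 18 | 3-(diethoxymethyl)-2-methylbut-3-en-2-yl methyl carbonate | C=C(C(OCC)OCC)C(C)(C)OC(=O)OC
F2 | step 18 | 3-formyl-2-methylbut-3-en-2-yl methyl carbonate | C=C(C=O)C(C)(C)OC(=O)OC
F3 | step 21 | 7-(2-methoxyethenyl) analogue of 40 (endo on C7, E/Z mixture) | C=C(C)[C@H](C[C@@H](O[Si](c1ccccc1)(c1ccccc1)C(C)(C)C)C(=C)C)C[C@@]12C[C@@H](C=COC)C(C)(C)[C@@](CC=C(C)C)(C(=O)C(C(=O)c3ccc(O[Si](C(C)C)(C(C)C)C(C)C)c(O[Si](C(C)C)(C(C)C)C(C)C)c3)=C1O)C2=O
F4 | step 21 | 7-(2-oxoethyl) analogue of 40 (endo on C7) | C=C(C)[C@H](C[C@@H](O[Si](c1ccccc1)(c1ccccc1)C(C)(C)C)C(=C)C)C[C@@]12C[C@@H](CC=O)C(C)(C)[C@@](CC=C(C)C)(C(=O)C(C(=O)c3ccc(O[Si](C(C)C)(C(C)C)C(C)C)c(O[Si](C(C)C)(C(C)C)C(C)C)c3)=C1O)C2=O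
F5 | step 15 | diarylmethanol from 17 and 21 (no prenyl group; carbinol epimers) | C=C(C)[C@H](C[C@@H](O[Si](c1ccccc1)(c1ccccc1)C(C)(C)C)C(=C)C)Cc1c(OCOC)cc(OCOC)c(C(O)c2ccc(O[Si](C(C)C)(C(C)C)C(C)C)c(O[Si](C(C)C)(C(C)C)C(C)C)c2)c1OCOC
F6 | step 15 | benzophenone from F5 (no prenyl group) | C=C(C)[C@H](C[C@@H](O[Si](c1ccccc1)(c1ccccc1)C(C)(C)C)C(=C)C)Cc1c(OCOC)cc(OCOC)c(C(=O)c2ccc(O[Si](C(C)C)(C(C)C)C(C)C)c(O[Si](C(C)C)(C(C)C)C(C)C)c2)c1OCOC
F7 | step 15 | des-prenyl analogue of 25 (2-aroyl-4-alkylphloroglucinol) | C=C(C)[C@H](C[C@@H](O[Si](c1ccccc1)(c1ccccc1)C(C)(C)C)C(=C)C)Cc1c(O)cc(O)c(C(=O)c2ccc(O[Si](C(C)C)(C(C)C)C(C)C)c(O[Si](C(C)C)(C(C)C)C(C)C)c2)c1O
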